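Side chain numbering: C1' (ArO–CH2), C2' and C3' (oxirane carbons, CH3 on C3'), C4', C5' (carbinol), C6'=C7'(CH3)2. The enabling feature is that the C3'–O and C5'–O bonds are 1,3-syn and C1' and C4' are cis on the oxirane ring, so the oxirane oxygen can be passed from a C5' carbonate to a Z-C2'=C3' alkene.
Cuts, in retrosynthetic order: C6'=C7' (cross-metathesis; vinyl stands in for isobutenyl so that only one electron-rich alkene meets the iodine electrophile), oxirane O–C2' (from a C2' iodide), C3'–O and C2'–I (iodocarbonate cyclisation), ArO–C1' (Mitsunobu), C3'–CH3 (cuprate), C1'–C2' (acetylide acylation), C4'–C5' (propargylation of acrolein).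
Forward: the enyne carbinol holding C2'–C6' is made and resolved, and C1' and the C3' methyl group are added with Z geometry. The coumarin is then attached, the 1,3-dioxan-2-one ring closes and is traded for the oxirane ring, and the gem-dimethyl terminus comes last.
Stereochemistry: C5' (S) comes from a Sharpless kinetic resolution and the Z-alkene from syn-carbocupration. C3' (R) is set by 1,3-induction from C5' in a chair transition state. C2' is set by anti addition to the Z-alkene (R in the iodide) and is inverted to S when the oxirane closes.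

Key step: step 10

Remark on the chemistry: 7-hydroxy-8-methoxycoumarin is taken as a purchased material, and C5' is set before the aryl ether is in place so that no β,γ-unsaturated aldehyde carrying a vinylogous aryloxide leaving group has to be handled.

Step 1
Reactants: 1 acrolein; 2 propargyl bromide
Product: 4 rac-hex-1-en-5-yn-3-ol, via allenylzinc bromide 3 (not isolated)
Conditions: Zn dust, THF, 0 °C to rt; then cold 1 M HCl
Reagents that add atoms: none
Why: Barbier-type propargylation in which zinc inserts into 2 to give allenylzinc bromide 3, which adds 1,2 to the aldehyde of 1 through a cyclic SE2' transition state and should give the homopropargylic alcohol, with C5' still racemic.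

Step 2
Reactants: 4 rac-hex-1-en-5-yn-3-ol
Product: 5 (3S)-hex-1-en-5-yn-3-ol
Conditions: Ti(OiPr)4 (10 mol %), D-(−)-DIPT (15 mol %), t-BuOOH (0.6 equiv), 4 Å MS, CH2Cl2, −20 °C
Reagents that add atoms: none
Why: Sharpless kinetic resolution of a 1-alken-3-ol, in which D-(−)-DIPT makes the (R)-enantiomer epoxidise much faster, so that at a little over half conversion the unreacted alcohol should be the (S)-form that becomes C5', the alkyne being inert to Ti(OiPr)4/t-BuOOH.

Step 3
Reactants: 5 (3S)-hex-1-en-5-yn-3-ol
Product: 6 (3S)-3-(tert-butyldimethylsilyloxy)hex-1-en-5-yne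
Conditions: TBSCl, imidazole, CH2Cl2, 0 °C to rt
Reagents that add atoms: tert-butyldimethylsilyl chloride, CC(C)(C)[Si](C)(C)Cl
Why: Imidazole-promoted silylation of a secondary alcohol masks the hydroxyl proton for the organometallic steps and does not touch the stereocentre.

Step 4
Reactants: 6 (3S)-3-(tert-butyldimethylsilyloxy)hex-1-en-5-yne
Product: 8 methyl (5S)-5-(tert-butyldimethylsilyloxy)hept-6-en-2-ynoate, via lithium acetylide 7 (not isolated)
Conditions: n-BuLi, THF, −78 °C; then ClCO2Me, −78 °C to 0 °C
Reagents that add atoms: methyl chloroformate, COC(=O)Cl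
Why: Deprotonation of the terminal alkyne and C-acylation of the lithium acetylide with a chloroformate is a routine way to 2-ynoates and adds C1' at the ester oxidation level.

Step 5
Reactants: 8 methyl (5S)-5-(tert-butyldimethylsilyloxy)hept-6-en-2-ynoate
Product: 9 methyl (2Z,5S)-5-(tert-butyldimethylsilyloxy)-3-methylhepta-2,6-dienoate
Conditions: Me2CuLi (from CuI and 2 MeLi), THF, −78 °C; sat. aq NH4Cl added at −78 °C
Reagents that add atoms: lithium dimethylcuprate Me2CuLi, [Li+].C[Cu-]C
Why: Conjugate syn-carbocupration of a 2-ynoate puts CH3 and copper on the same side, and protonation of the alkenylcuprate at −78 °C, before it can equilibrate through the allenolate, should leave C4' cis to the ester carbon, which is the Z-alkene.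

Step 6
Reactants: 9 methyl (2Z,5S)-5-(tert-butyldimethylsilyloxy)-3-methylhepta-2,6-dienoate
Product: 10 (2Z,5S)-5-(tert-butyldimethylsilyloxy)-3-methylhepta-2,6-dien-1-ol
Conditions: i-Bu2AlH (2.5 equiv), CH2Cl2, −78 °C; aq potassium sodium tartrate
Reagents that add atoms: none
Why: 1,2-Reduction of an α,β-unsaturated ester with i-Bu2AlH goes to the allylic alcohol without conjugate reduction or change of the alkene geometry.

Step 7
Reactants: 10 (2Z,5S)-5-(tert-butyldimethylsilyloxy)-3-methylhepta-2,6-dien-1-ol; 11 7-hydroxy-8-methoxycoumarin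
Product: 12 7-{[(2Z,5S)-5-(tert-butyldimethylsilyloxy)-3-methylhepta-2,6-dienyl]oxy}-8-methoxycoumarin
Conditions: PPh3, DIAD, THF, 0 °C to rt
Reagents that add atoms: none
Why: Mitsunobu etherification in which the acidic phenol 11 displaces the oxyphosphonium group at the primary carbon C1' by SN2 under neutral conditions, so the Z-alkene, the silyl ether and the lactone should stay untouched.

Step 8
Reactants: 12 7-{[(2Z,5S)-5-(tert-butyldimethylsilyloxy)-3-methylhepta-2,6-dienyl]oxy}-8-methoxycoumarin
Product: 13 7-{[(2Z,5S)-5-hydroxy-3-methylhepta-2,6-dienyl]oxy}-8-methoxycoumarin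
Conditions: HF·pyridine, pyridine, THF, 0 °C to rt
Reagents that add atoms: none
Why: Fluoride-driven cleavage of the Si–O bond under buffered conditions spares the base-sensitive lactone and the allyl aryl ether and leaves C5' unchanged.

Step 9
Reactants: 13 7-{[(2Z,5S)-5-hydroxy-3-methylhepta-2,6-dienyl]oxy}-8-methoxycoumarin; 14 di-tert-butyl dicarbonate
Product: 15 7-{[(2Z,5S)-5-(tert-butoxycarbonyloxy)-3-methylhepta-2,6-dienyl]oxy}-8-methoxycoumarin
Conditions: DMAP (0.2 equiv), MeCN, rt
Reagents that add atoms: none
Why: DMAP-catalysed O-acylation of the secondary alcohol with 14 gives the mixed tert-butyl carbonate with retention at C5', without the strong base that the coumarin would not tolerate.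

Step 10
Reactants: 15 7-{[(2Z,5S)-5-(tert-butoxycarbonyloxy)-3-methylhepta-2,6-dienyl]oxy}-8-methoxycoumarin
Product: 16 7-{(2R)-2-iodo-2-[(4R,6S)-4-methyl-2-oxo-6-vinyl-1,3-dioxan-4-yl]ethoxy}-8-methoxycoumarin
Conditions: IBr (1.1 equiv), PhMe/CH2Cl2, −85 °C; aq Na2S2O3/NaHCO3
Reagents that add atoms: iodine monobromide, IBr
Why: IBr transfers I+ reversibly to the most electron-rich alkene, C2'=C3'; the carbonyl oxygen of the C5' tert-butyl carbonate opens the iodonium ion from the rear at the tertiary carbon C3' (C3'–O bond) while iodine stays on C2' (C2'–I bond), and bromide then strips the tert-butyl group from the dioxanylium ion, which makes the closure irreversible. The closest known reaction type is the low-temperature IBr version of the iodocarbonate cyclisation of homoallylic tert-butyl carbonates, the standard entry to syn-1,3-diol carbonates and syn-epoxy alcohols. The 1,3-dioxan-2-one ring closes in the 6-exo-trig mode; the 7-endo mode would need attack at the secondary carbon C2', which is also deactivated by the adjacent CH2OAr group. C3' is controlled by C5' through a chair-like transition state with the vinyl group and the C2' arm equatorial and the C3' methyl group axial, because the other chair pushes C5' against C1', the substituent cis to C4' on the Z-alkene (A(1,3) strain); this puts the new C3'–O bond syn to C5'–O (4R from 6S). C2' is controlled by the stereospecific anti addition to the Z-alkene, which ties its configuration (R) to that of C3'. The step needs chemoselectivity for C2'=C3' over the vinyl group, the pyranone C3=C4 bond and the benzene ring, and this is secured by the higher nucleophilicity of the trisubstituted alkene, the inductive deactivation of the monosubstituted vinyl group by the allylic carbonate, about one equivalent of IBr and the low temperature.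

Step 11
Reactants: 16 7-{(2R)-2-iodo-2-[(4R,6S)-4-methyl-2-oxo-6-vinyl-1,3-dioxan-4-yl]ethoxy}-8-methoxycoumarin
Product: 18 7-{[(2S,3R)-3-[(2S)-2-hydroxybut-3-enyl]-3-methyloxiran-2-yl]methoxy}-8-methoxycoumarin, via iodo diol 17 (not isolated)
Conditions: K2CO3 (3 equiv), MeOH, 0 °C to rt
Reagents that add atoms: none
Why: Base-catalysed transesterification of the cyclic carbonate with methanol frees the C3' and C5' hydroxyl groups, and the C3' alkoxide of iodo diol 17 displaces the neighbouring iodide in an intramolecular Williamson reaction (3-exo-tet, faster than five-ring ether formation from C5'–O) with inversion at C2' (R to S), which should give the oxirane with C1' and C4' cis.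

Step 12
Reactants: 18 7-{[(2S,3R)-3-[(2S)-2-hydroxybut-3-enyl]-3-methyloxiran-2-yl]methoxy}-8-methoxycoumarin; 19 2-methylbut-2-ene
Product: 20 7-{[(2S,3R)-3-[(2S)-2-hydroxy-4-methylpent-3-enyl]-3-methyloxiran-2-yl]methoxy}-8-methoxycoumarin (CNP0223665.2)
Conditions: second-generation Hoveyda–Grubbs catalyst RuCl2(H2IMes)(=CH-C6H4-2-O-i-Pr) (5 mol %), 1,4-benzoquinone (10 mol %), 19 as cosolvent, CH2Cl2, 40 °C, sealed tube
Reagents that add atoms: none
Why: Olefin cross-metathesis of a terminal alkene with 2-methylbut-2-ene as isobutylidene donor is a known way to prenyl-type trisubstituted alkenes, the pyranone C3=C4 bond is too electron-poor to take part, and no stereocentre is involved.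

Compound list
1 | acrolein (prop-2-enal) | C=CC=O | starting material
2 | propargyl bromide (3-bromoprop-1-yne) | C#CCBr | starting material
3 | allenylzinc bromide | C=C=C[Zn]Br | intermediate
4 | rac-hex-1-en-5-yn-3-ol | C#CCC(O)C=C | intermediate
5 | (3S)-hex-1-en-5-yn-3-ol | C#CC[C@H](O)C=C | intermediate
6 | (3S)-3-(tert-butyldimethylsilyloxy)hex-1-en-5-yne | C#CC[C@H](O[Si](C)(C)C(C)(C)C)C=C | intermediate
7 | lithium acetylide of 6 | [Li]C#CC[C@H](O[Si](C)(C)C(C)(C)C)C=C | intermediate
8 | methyl (5S)-5-(tert-butyldimethylsilyloxy)hept-6-en-2-ynoate | COC(=O)C#CC[C@H](O[Si](C)(C)C(C)(C)C)C=C | intermediate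
9 | methyl (2Z,5S)-5-(tert-butyldimethylsilyloxy)-3-methylhepta-2,6-dienoate | COC(=O)/C=C(C)\C[C@H](O[Si](C)(C)C(C)(C)C)C=C | intermediate
10 | (2Z,5S)-5-(tert-butyldimethylsilyloxy)-3-methylhepta-2,6-dien-1-ol | OC/C=C(C)\C[C@H](O[Si](C)(C)C(C)(C)C)C=C | intermediate
11 | 7-hydroxy-8-methoxycoumarin | COc1c(O)ccc2ccc(=O)oc12 | starting material
12 | 7-{[(2Z,5S)-5-(tert-butyldimethylsilyloxy)-3-methylhepta-2,6-dienyl]oxy}-8-methoxycoumarin | COc1c(OC/C=C(C)\C[C@H](O[Si](C)(C)C(C)(C)C)C=C)ccc2ccc(=O)oc12 | intermediate
13 | 7-{[(2Z,5S)-5-hydroxy-3-methylhepta-2,6-dienyl]oxy}-8-methoxycoumarin | COc1c(OC/C=C(C)\C[C@H](O)C=C)ccc2ccc(=O)oc12 | intermediate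
14 | di-tert-butyl dicarbonate | CC(C)(C)OC(=O)OC(=O)OC(C)(C)C | starting material
15 | 7-{[(2Z,5S)-5-(tert-butoxycarbonyloxy)-3-methylhepta-2,6-dienyl]oxy}-8-methoxycoumarin | COc1c(OC/C=C(C)\C[C@H](OC(=O)OC(C)(C)C)C=C)ccc2ccc(=O)oc12 | intermediate
16 | 7-{(2R)-2-iodo-2-[(4R,6S)-4-methyl-2-oxo-6-vinyl-1,3-dioxan-4-yl]ethoxy}-8-methoxycoumarin | I[C@H](COc1ccc2ccc(=O)oc2c1OC)[C@@]1(C)C[C@@H](C=C)OC(=O)O1 | intermediate
17 | 7-{[(2R,3R,5S)-3,5-dihydroxy-2-iodo-3-methylhept-6-enyl]oxy}-8-methoxycoumarin (iodo diol) | I[C@H](COc1ccc2ccc(=O)oc2c1OC)[C@](C)(O)C[C@H](O)C=C | intermediate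
18 | 7-{[(2S,3R)-3-[(2S)-2-hydroxybut-3-enyl]-3-methyloxiran-2-yl]methoxy}-8-methoxycoumarin | COc1c(OC[C@@H]2O[C@]2(C)C[C@H](O)C=C)ccc2ccc(=O)oc12 | intermediate
19 | 2-methylbut-2-ene | CC=C(C)C | starting material
20 | 7-{[(2S,3R)-3-[(2S)-2-hydroxy-4-methylpent-3-enyl]-3-methyloxiran-2-yl]methoxy}-8-methoxycoumarin | COc1c(OC[C@@H]2O[C@]2(C)C[C@H](O)C=C(C)C)ccc2ccc(=O)oc12 | target

Total step count: 12. Longest linear sequence: 12 steps (from 1 and 2 to 20).

Steps most likely to fail

Step 10. The closure may suffer from poor facial selectivity at the quaternary centre C3', since the favoured chair has to carry an axial methyl group. The electrophile may also be diverted to the vinyl group or to the dialkoxy-substituted benzene ring. The fallback replaces halocyclisation by hydroxyl-directed epoxidation; it sets out from 13 and comes back to the route at 18. With VO(acac)2 (cat.) and t-BuOOH in CH2Cl2 at 0 °C, the vanadate ester of the C5' hydroxyl group should hand the peroxide oxygen to the Z-trisubstituted alkene. The transition state is the same kind of chair (vinyl equatorial, C5' held away from C1'), so the oxygen should reach the same face, while the monosubstituted vinyl group is far less nucleophilic. Steps 9 to 11 drop out and no compound outside the list is made (F0).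

Step 12. The metathesis may stall at the branched allylic position, transfer ethylidene in place of isobutylidene, or lose catalyst to ruthenium hydrides that move the double bond of the free allylic alcohol. The fallback builds C6'=C7' by carbonyl olefination; it sets out from 18 and comes back at 20. Silylation (TESCl, imidazole, CH2Cl2) should give the triethylsilyl ether of 18 F1. Lemieux–Johnson cleavage (OsO4 cat., NaIO4, 2,6-lutidine, dioxane/H2O) of the vinyl group, the only alkene that is not electron-poor, should give the α-silyloxy aldehyde F2. Wittig olefination with isopropylidenetriphenylphosphorane (i-PrPPh3I, n-BuLi, THF, −78 °C to 0 °C) should give the triethylsilyl ether of 20 F3, and HF·pyridine in THF at 0 °C then frees 20.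

Step 5. The alkene geometry may erode if the alkenylcuprate equilibrates through its allenolate before it is protonated. The fallback locks the geometry in a ring; it sets out from 8 and comes back at 13. HF·pyridine should give methyl (5S)-5-hydroxyhept-6-en-2-ynoate F4. Me2CuLi (over 2 equiv, THF, −78 °C), followed by a mildly acidic work-up, should give (6S)-4-methyl-6-vinyl-5,6-dihydro-2H-pyran-2-one F5. Only the Z-adduct can lactonise, so any E-ester stays open-chain and is removed by chromatography. Excess i-Bu2AlH (CH2Cl2, −78 °C to 0 °C) should open the lactone to (2Z,5S)-3-methylhepta-2,6-diene-1,5-diol F6. A Mitsunobu reaction with 11 (PPh3, DIAD, THF, 0 °C), selective for the primary allylic hydroxyl group, then gives 13 without passing through 9, 10 and 12.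

Further compounds
F0 | step 10 | none | none
F1 | step 12 | 7-{[(2S,3R)-3-methyl-3-[(2S)-2-(triethylsilyloxy)but-3-enyl]oxiran-2-yl]methoxy}-8-methoxycoumarin | COc1c(OC[C@@H]2O[C@]2(C)C[C@H](O[Si](CC)(CC)CC)C=C)ccc2ccc(=O)oc12
F2 | step 12 | (2S)-3-[(2R,3S)-3-{[(8-methoxy-2-oxochromen-7-yl)oxy]methyl}-2-methyloxiran-2-yl]-2-(triethylsilyloxy)propanal | COc1c(OC[C@@H]2O[C@]2(C)C[C@H](O[Si](CC)(CC)CC)C=O)ccc2ccc(=O)oc12
F3 | step 12 | 7-{[(2S,3R)-3-methyl-3-[(2S)-4-methyl-2-(triethylsilyloxy)pent-3-enyl]oxiran-2-yl]methoxy}-8-methoxycoumarin | COc1c(OC[C@@H]2O[C@]2(C)C[C@H](O[Si](CC)(CC)CC)C=C(C)C)ccc2ccc(=O)oc12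
F4 | step 5 | methyl (5S)-5-hydroxyhept-6-en-2-ynoate | COC(=O)C#CC[C@H](O)C=C
F5 | step 5 | (6S)-4-methyl-6-vinyl-5,6-dihydro-2H-pyran-2-one | CC1=CC(=O)O[C@H](C=C)C1
F6 | step 5 | (2Z,5S)-3-methylhepta-2,6-diene-1,5-diol | OC/C=C(C)\C[C@H](O)C=C
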